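**Strategy**

Everything rests on cutting the alkyl aryl ether between the C8 oxygen and the oxygen-bearing carbon of ring B. That carbon sits between the two methoxy-bearing carbons and para to the propenyl group, so it can arrive as a bromoarene. A palladium-catalysed C–O cross-coupling joins it to the free C8 hydroxyl of a lactate-derived carbinol in one operation, leaving C8 untouched. The precursor is (1R,2S)-1-(methoxymethoxy)-1-(3,4,5-trimethoxyphenyl)propan-2-ol: ring A is already attached, and the future C7 ketone is held as a small, non-migrating MOM-protected carbinol, so C8 carries no acidic hydrogen during the basic coupling. Acetal removal and oxidation then give the target.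

Key step: step 8

**Remarks on the chemistry**

- Numbering: ring A is the 3,4,5-trimethoxyphenyl ring, C7 the carbon that becomes the carbonyl, C8 the methyl-bearing stereocentre, and ring B the 2,6-dimethoxy-4-propenylphenoxy ring.
- Assumption: C7 is drawn throughout as the anti (1R) epimer expected from Felkin–Anh addition. Its configuration is erased in step 10, so any syn epimer can be carried along without separation.
- C8 of the target is S. It comes unchanged from ethyl (S)-lactate, because the order of substituent priorities at that carbon (O, C7, CH3, H) never changes.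
- RockPhos is 2-(di-tert-butylphosphino)-3-methoxy-6-methyl-2′,4′,6′-triisopropylbiphenyl.

**Route**

Step 1
Reactants: 1 ethyl (S)-lactate
Product: 2 ethyl (S)-2-[(tert-butyldimethylsilyl)oxy]propanoate
Conditions: TBSCl, imidazole, DMF, 0 °C → rt
Reagents that add atoms: tert-butyldimethylsilyl chloride, CC(C)(C)[Si](C)(C)Cl
Why: Imidazole-promoted O-silylation of a secondary alcohol is routine and does not touch the lactate stereocentre, which becomes C8.

Step 2
Reactants: 2 ethyl (S)-2-[(tert-butyldimethylsilyl)oxy]propanoate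
Product: 3 (S)-2-[(tert-butyldimethylsilyl)oxy]propanal
Conditions: i-Bu2AlH (1.1 equiv), CH2Cl2, −78 °C; MeOH, then aq potassium sodium tartrate (KNaC4H4O6)
Reagents that add atoms: none
Why: Partial reduction of an ester with i-Bu2AlH at −78 °C stops at the tetrahedral aluminium hemiacetal, which collapses to the aldehyde only on work-up; the crude α-silyloxy aldehyde is used at once so that C8 is not epimerised.

Step 3
Reactants: 3 (S)-2-[(tert-butyldimethylsilyl)oxy]propanal; 4 5-bromo-1,2,3-trimethoxybenzene
Product: 6 (1R,2S)-2-[(tert-butyldimethylsilyl)oxy]-1-(3,4,5-trimethoxyphenyl)propan-1-ol, via arylmagnesium bromide 5 (not isolated)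
Conditions: 4, Mg turnings, THF, reflux; then 3, THF, −78 → −40 °C; aq NH4Cl
Reagents that add atoms: none
Why: Grignard formation followed by 1,2-addition to the aldehyde builds the ring A–C7 bond, and Felkin–Anh attack anti to the non-chelating silyloxy group should favour the anti (1R) carbinol, whose configuration is in any case erased in step 10.

Step 4
Reactants: 6 (1R,2S)-2-[(tert-butyldimethylsilyl)oxy]-1-(3,4,5-trimethoxyphenyl)propan-1-ol
Product: 7 tert-butyl{[(1R,2S)-1-(methoxymethoxy)-1-(3,4,5-trimethoxyphenyl)propan-2-yl]oxy}dimethylsilane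
Conditions: MOMCl, i-Pr2NEt, n-Bu4NI (cat.), CH2Cl2, 0 → 40 °C
Reagents that add atoms: chloromethyl methyl ether, COCCl
Why: Alkylation of the hindered benzylic hydroxyl with MOMCl under amine base (acetal formation through the oxocarbenium ion, iodide-assisted) is reliable, and without an alkoxide the neighbouring silyl ether cannot migrate.

Step 5
Reactants: 7 tert-butyl{[(1R,2S)-1-(methoxymethoxy)-1-(3,4,5-trimethoxyphenyl)propan-2-yl]oxy}dimethylsilane
Product: 8 (1R,2S)-1-(methoxymethoxy)-1-(3,4,5-trimethoxyphenyl)propan-2-ol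
Conditions: n-Bu4NF, THF, 0 °C → rt
Reagents that add atoms: none
Why: Fluoride-induced desilylation frees only the C8 hydroxyl, since the MOM acetal is inert to n-Bu4NF and cannot shift between oxygens.

Step 6
Reactants: 9 4-bromo-3,5-dimethoxybenzaldehyde; 10 ethylmagnesium bromide
Product: 11 1-(4-bromo-3,5-dimethoxyphenyl)propan-1-ol (racemic)
Conditions: THF, −20 → 0 °C; aq NH4Cl
Reagents that add atoms: none
Why: Grignard 1,2-addition to the aryl aldehyde is fast at low temperature, where EtMgBr does not exchange with the aryl bromide; the new carbinol centre is racemic and is removed in step 7.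

Step 7
Reactants: 11 1-(4-bromo-3,5-dimethoxyphenyl)propan-1-ol
Product: 12 2-bromo-1,3-dimethoxy-5-[(E)-prop-1-enyl]benzene
Conditions: p-TsOH·H2O (cat.), toluene, reflux, Dean–Stark trap
Reagents that add atoms: none
Why: Acid-catalysed E1 dehydration of the benzylic alcohol with azeotropic removal of water should give the conjugated alkene, the E isomer being the thermodynamic product.

Step 8
Reactants: 8 (1R,2S)-1-(methoxymethoxy)-1-(3,4,5-trimethoxyphenyl)propan-2-ol (1.0 equiv); 12 2-bromo-1,3-dimethoxy-5-[(E)-prop-1-enyl]benzene (1.3 equiv)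
Product: 13 5-[(1R,2S)-2-{2,6-dimethoxy-4-[(E)-prop-1-enyl]phenoxy}-1-(methoxymethoxy)propyl]-1,2,3-trimethoxybenzene
Conditions: [(allyl)PdCl]2 (2.5 mol %), RockPhos (7.5 mol %), Cs2CO3 (2 equiv), toluene, 90 °C
Reagents that add atoms: none
Why: Zerovalent palladium carrying one RockPhos ligand should insert into the C–Br bond of 12, the caesium alkoxide of 8 should replace bromide on divalent palladium, and C–O reductive elimination should release 13; this is the established palladium-catalysed etherification of secondary alcohols with aryl bromides under bulky biarylphosphine ligation, here applied to a doubly ortho-substituted, electron-rich bromide. No ring is closed and no stereocentre is created; C8 keeps its S configuration because only its O–H bond is exchanged for an O–aryl bond and, with C7 still a carbinol ether, the C8 hydrogen is not acidic towards Cs2CO3. The selectivity that matters is reductive elimination over β-hydride elimination from the palladium alkoxide, which would give the debrominated arene and the C8 ketone and, if reversible, could scramble C8; the bulk of the ligand together with the two ortho methoxy groups of ring B crowds the metal and should speed reductive elimination. Site selectivity is secured by the substrate, since 8 has a single free hydroxyl, its C7 oxygen sits in an acetal that cannot migrate to the C8 alkoxide, and the internal (E)-propenyl alkene is a poor Heck acceptor.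

Step 9
Reactants: 13 5-[(1R,2S)-2-{2,6-dimethoxy-4-[(E)-prop-1-enyl]phenoxy}-1-(methoxymethoxy)propyl]-1,2,3-trimethoxybenzene
Product: 15 (1R,2S)-2-{2,6-dimethoxy-4-[(E)-prop-1-enyl]phenoxy}-1-(3,4,5-trimethoxyphenyl)propan-1-ol, via alkoxymethyl bipyridinium triflate 14 (not isolated)
Conditions: Me3SiOTf (2 equiv), 2,2′-bipyridyl (3 equiv), CH2Cl2, 0 °C → rt; then H2O, rt
Reagents that add atoms: none
Why: In this non-protic acetal cleavage Me3SiOTf silylates the terminal methoxy oxygen, 2,2′-bipyridyl traps the resulting oxocarbenium ion as the pyridinium salt 14 and buffers the medium, and water then hydrolyses 14 to the alcohol, so that neither the benzylic C7–O bond nor the propenyl group meets a strong protic acid.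

Step 10
Reactants: 15 (1R,2S)-2-{2,6-dimethoxy-4-[(E)-prop-1-enyl]phenoxy}-1-(3,4,5-trimethoxyphenyl)propan-1-ol
Product: 16 (S)-2-{2,6-dimethoxy-4-[(E)-prop-1-enyl]phenoxy}-1-(3,4,5-trimethoxyphenyl)propan-1-one
Conditions: Dess–Martin periodinane, NaHCO3, CH2Cl2, 0 °C → rt; aq Na2S2O3/NaHCO3
Reagents that add atoms: none
Why: Dess–Martin oxidation of the secondary benzylic alcohol under NaHCO3 buffer is fast and nearly neutral, so that both C7 epimers converge on the ketone while the now enolisable C8 centre should keep its S configuration.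

**Compound list**

1 | ethyl (S)-lactate | C[C@H](O)C(=O)OCC | starting material
2 | ethyl (S)-2-[(tert-butyldimethylsilyl)oxy]propanoate | C[C@H](O[Si](C)(C)C(C)(C)C)C(=O)OCC | intermediate
3 | (S)-2-[(tert-butyldimethylsilyl)oxy]propanal | C[C@H](O[Si](C)(C)C(C)(C)C)C=O | intermediate
4 | 5-bromo-1,2,3-trimethoxybenzene | COc1cc(Br)cc(OC)c1OC | starting material
5 | (3,4,5-trimethoxyphenyl)magnesium bromide | COc1cc([Mg]Br)cc(OC)c1OC | intermediate (not isolated)
6 | (1R,2S)-2-[(tert-butyldimethylsilyl)oxy]-1-(3,4,5-trimethoxyphenyl)propan-1-ol | C[C@H](O[Si](C)(C)C(C)(C)C)[C@H](O)c1cc(OC)c(OC)c(OC)c1 | intermediate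
7 | tert-butyl{[(1R,2S)-1-(methoxymethoxy)-1-(3,4,5-trimethoxyphenyl)propan-2-yl]oxy}dimethylsilane | C[C@H](O[Si](C)(C)C(C)(C)C)[C@H](OCOC)c1cc(OC)c(OC)c(OC)c1 | intermediate
8 | (1R,2S)-1-(methoxymethoxy)-1-(3,4,5-trimethoxyphenyl)propan-2-ol | C[C@H](O)[C@H](OCOC)c1cc(OC)c(OC)c(OC)c1 | intermediate
9 | 4-bromo-3,5-dimethoxybenzaldehyde | O=Cc1cc(OC)c(Br)c(OC)c1 | starting material
10 | ethylmagnesium bromide | CC[Mg]Br | starting material
11 | 1-(4-bromo-3,5-dimethoxyphenyl)propan-1-ol (racemic) | CCC(O)c1cc(OC)c(Br)c(OC)c1 | intermediate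
12 | 2-bromo-1,3-dimethoxy-5-[(E)-prop-1-enyl]benzene | C/C=C/c1cc(OC)c(Br)c(OC)c1 | intermediate
13 | 5-[(1R,2S)-2-{2,6-dimethoxy-4-[(E)-prop-1-enyl]phenoxy}-1-(methoxymethoxy)propyl]-1,2,3-trimethoxybenzene | C/C=C/c1cc(OC)c(O[C@@H](C)[C@H](OCOC)c2cc(OC)c(OC)c(OC)c2)c(OC)c1 | intermediate
14 | 1-{[(1R,2S)-2-{2,6-dimethoxy-4-[(E)-prop-1-enyl]phenoxy}-1-(3,4,5-trimethoxyphenyl)propoxy]methyl}-2-(pyridin-2-yl)pyridin-1-ium trifluoromethanesulfonate | C/C=C/c1cc(OC)c(O[C@@H](C)[C@H](OC[n+]2ccccc2-c2ccccn2)c2cc(OC)c(OC)c(OC)c2)c(OC)c1.[O-]S(=O)(=O)C(F)(F)F | intermediate (not isolated)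
15 | (1R,2S)-2-{2,6-dimethoxy-4-[(E)-prop-1-enyl]phenoxy}-1-(3,4,5-trimethoxyphenyl)propan-1-ol | C/C=C/c1cc(OC)c(O[C@@H](C)[C@H](O)c2cc(OC)c(OC)c(OC)c2)c(OC)c1 | intermediate
16 | (S)-2-{2,6-dimethoxy-4-[(E)-prop-1-enyl]phenoxy}-1-(3,4,5-trimethoxyphenyl)propan-1-one | C/C=C/c1cc(OC)c(O[C@@H](C)C(=O)c2cc(OC)c(OC)c(OC)c2)c(OC)c1 | target

**Step count and risks**

Total step count: 10.
Longest linear sequence: 8 steps (steps 1–5, 8, 9 and 10); steps 6 and 7 form the two-step branch to bromide 12.

The three steps most likely to fail: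

1. Step 8. β-Hydride elimination from the palladium alkoxide may outrun C–O reductive elimination, which would debrominate the arene and oxidise the carbinol, and if reversible could erode the configuration at C8. Oxidative addition at the hindered, electron-rich C–Br bond may also stall. The fallback forms the C8–O bond by Mitsunobu inversion before ring A is attached. It sets out from bromide 12, which bromine–lithium exchange (n-BuLi, THF, −78 °C), borylation with B(OMe)3 and oxidation (H2O2, NaOH) should convert into (E)-2,6-dimethoxy-4-(prop-1-enyl)phenol F1. A Mitsunobu reaction (PPh3, DIAD, THF, 0 °C → rt) of this phenol with purchased ethyl (R)-lactate F2 should give, with inversion, ethyl (S)-2-{2,6-dimethoxy-4-[(E)-prop-1-enyl]phenoxy}propanoate F3. Partial reduction with i-Bu2AlH at −78 °C should give (S)-2-{2,6-dimethoxy-4-[(E)-prop-1-enyl]phenoxy}propanal F4. Addition of the Grignard reagent 5 at −78 °C then returns to the route at alcohol 15 (either C7 epimer serves), ready for step 10.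

2. Step 9. Acetal cleavage may be accompanied by ionisation at benzylic C7 or by cationic attack on the propenyl double bond, or hydrolysis of the pyridinium intermediate may stay incomplete. The fallback changes the C7 protecting group to a ketal that is cleaved under nearly neutral conditions. It sets out from alcohol 6, which 2-methoxypropene and catalytic pyridinium p-toluenesulfonate (CH2Cl2, 0 °C) should convert into tert-butyl{[(1R,2S)-1-[(2-methoxypropan-2-yl)oxy]-1-(3,4,5-trimethoxyphenyl)propan-2-yl]oxy}dimethylsilane F5. Desilylation with n-Bu4NF should give (1R,2S)-1-[(2-methoxypropan-2-yl)oxy]-1-(3,4,5-trimethoxyphenyl)propan-2-ol F6. Coupling with 12 under the conditions of step 8 should give 5-[(1R,2S)-2-{2,6-dimethoxy-4-[(E)-prop-1-enyl]phenoxy}-1-[(2-methoxypropan-2-yl)oxy]propyl]-1,2,3-trimethoxybenzene F7. Brief treatment with AcOH–THF–H2O at rt releases the alcohol, and the route is rejoined at 15.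

3. Step 3. The basic Grignard reagent may enolise the α-silyloxy aldehyde, which would erode the configuration at C8 and leave aldehyde unconsumed, or the silyl group may migrate to the new magnesium alkoxide. The fallback replaces addition to the aldehyde by acylation and reduction, so that no free carbonyl lies next to C8 while base is present. It sets out from ester 2, which MeNH(OMe)·HCl and i-PrMgCl (THF, −20 °C) should convert into (S)-2-[(tert-butyldimethylsilyl)oxy]-N-methoxy-N-methylpropanamide F8. The Grignard reagent 5 should add once, through the chelated tetrahedral intermediate, to give (S)-2-[(tert-butyldimethylsilyl)oxy]-1-(3,4,5-trimethoxyphenyl)propan-1-one F9. Reduction with NaBH4 (MeOH, −20 °C) returns to the route at alcohol 6, either C7 epimer being acceptable.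

**Further compounds**

F1 | step 8 | (E)-2,6-dimethoxy-4-(prop-1-enyl)phenol | C/C=C/c1cc(OC)c(O)c(OC)c1
F2 | step 8 | ethyl (R)-lactate (purchased) | C[C@@H](O)C(=O)OCC
F3 | step 8 | ethyl (S)-2-{2,6-dimethoxy-4-[(E)-prop-1-enyl]phenoxy}propanoate | C/C=C/c1cc(OC)c(O[C@@H](C)C(=O)OCC)c(OC)c1
F4 | step 8 | (S)-2-{2,6-dimethoxy-4-[(E)-prop-1-enyl]phenoxy}propanal | C/C=C/c1cc(OC)c(O[C@@H](C)C=O)c(OC)c1
F5 | step 9 | tert-butyl{[(1R,2S)-1-[(2-methoxypropan-2-yl)oxy]-1-(3,4,5-trimethoxyphenyl)propan-2-yl]oxy}dimethylsilane | C[C@H](O[Si](C)(C)C(C)(C)C)[C@H](OC(C)(C)OC)c1cc(OC)c(OC)c(OC)c1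
F6 | step 9 | (1R,2S)-1-[(2-methoxypropan-2-yl)oxy]-1-(3,4,5-trimethoxyphenyl)propan-2-ol | C[C@H](O)[C@H](OC(C)(C)OC)c1cc(OC)c(OC)c(OC)c1
F7 | step 9 | 5-[(1R,2S)-2-{2,6-dimethoxy-4-[(E)-prop-1-enyl]phenoxy}-1-[(2-methoxypropan-2-yl)oxy]propyl]-1,2,3-trimethoxybenzene | C/C=C/c1cc(OC)c(O[C@@H](C)[C@H](OC(C)(C)OC)c2cc(OC)c(OC)c(OC)c2)c(OC)c1
F8 | step 3 | (S)-2-[(tert-butyldimethylsilyl)oxy]-N-methoxy-N-methylpropanamide | C[C@H](O[Si](C)(C)C(C)(C)C)C(=O)N(C)OC
F9 | step 3 | (S)-2-[(tert-butyldimethylsilyl)oxy]-1-(3,4,5-trimethoxyphenyl)propan-1-one | C[C@H](O[Si](C)(C)C(C)(C)C)C(=O)c1cc(OC)c(OC)c(OC)c1
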